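## Structural features

The target is a flavanonol 3-methyl ether: a chroman-4-one in which benzo ring A is fused to the dihydropyranone ring C, and C2 of ring C carries ring B, a 3-hydroxy-4,5-dimethoxyphenyl group. Ring A carries three oxygens in a row, 5-OH (hydrogen-bonded to the C4 carbonyl), 6-OH and 7-OMe, and C8 is unsubstituted. The only stereocentres, C2 and C3, are adjacent and both R, which places the C2 aryl group and the C3 methoxy group trans and diequatorial. C3 is alpha to the ketone and can epimerise (trans is the more stable arrangement). C2 is a benzylic ether carbon beta to the ketone, so a free enolate can expel O1, open ring C and erase C2. The 5,6-dihydroxy unit is an easily oxidised catechol and, like the 3'-phenol, has to stay masked until the end. The real difficulty is twofold: setting C2 absolutely and C3 relative to it without long-lived enolates, and telling apart seven oxygen substituents of which three end as free hydroxyls. The key step uses the fact that the C4 carbonyl carbon lies between C4a of ring A and C3, with O1 on the neighbouring C8a. Ring C can therefore be assembled from an ortho-iodophenol (C8a, C4a, O1), carbon monoxide (C4) and an aryl acetylene (C3, C2, ring B), giving a flat flavone whose C2=C3 bond is the handle for both stereocentres.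

## Logic of the disconnections

18 from 17: the O6–CH2Ph, O3'–CH2Ph and O5–CH3 bonds. The three free phenols, above all the 5,6-diol, should not pass through oxidations and alkylations. O5 differs from the other methoxy oxygens by being peri to the C4 carbonyl, so one chelating Lewis acid can remove that methyl together with both benzyl groups. The gain is that every earlier compound is fully O-protected and a single deprotection suffices. The demand is that BCl3 leaves the methyl groups on O7, O4', O5' and the C3 oxygen alone and does not ionise the C2–O1 bond.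

17 from 16: the O–CH3 bond on the C3 oxygen. Putting the methyl on last lets that oxygen be introduced as an electrophilic atom onto an enol. The gain is that 16 has one substituent fewer and a single alkylatable hydroxyl. The demand is a methylation that never forms an alkoxide, since base would open ring C or epimerise C3.

16 from 13, through 15 and 14: the C3–O bond. C3 is alpha to the ketone, and the aryl group on C2 shields one face of the enol double bond, so oxygen enters trans. The gain is one stereocentre and one heteroatom fewer, with the relative configuration becoming a consequence of C2. The demand is enolisation with immediate trapping so that O1 is not expelled, and attack of the oxidant anti to the aryl group.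

13 from 11, through 12: the C2–H and C3–H bonds. C2 becomes an sp2 carbon of a flat, achiral pyranone, so a chiral catalyst can set it by choosing a face. The gain is that no stereocentre is left and the ring to be built is fully conjugated and robust. The demand is face selection on a donor-substituted C=C bond, survival of both benzyl ethers, and a mild return of the over-reduced C4 carbinol to the ketone.

11 from 5, 8 and 9, through 10: the C4a–C4, C4–C3 and O1–C2 bonds. A carbonyl carbon between an arene carbon and C3 is the pattern left when carbon monoxide is inserted between an aryl halide and an alkyne terminus, and O1, ortho to C4a, can close onto the alkyne carbon that bears ring B. The gain is that ring C and the link to ring B are replaced by three components, two of them simple benzene derivatives. The demand is that insertion of 9 precedes coupling with 8 and that the phenol closes in the 6-endo rather than the 5-exo sense.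

5 from 4, 4 from 2 through 3, 2 from 1: the C–I bond, then the aryl C–O bond of the phenol (in the forward sense the formyl carbon is excised), then the O–CH2Ph bond. Compound 4 has a mirror plane through C1 and C4, so its two open positions are equivalent and iodination can give only one regioisomer. The formyl group of 1 marks the carbon that must carry the future O1, and the benzyl group singles out the future O6. The gain is a commercial start with all ring A substituents in place. The demand is mono-iodination and an oxidant that turns an aldehyde without a free para-hydroxyl into a phenol.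

8 from 7, 7 from 6: the C≡C bond between the former formyl carbon and one added carbon, then the O–CH2Ph bond. The formyl carbon of 6 is already at the right ring position and becomes C2; the added carbon becomes C3. The gain is a commercial start whose single phenol is the one that must end free. The demand is a one-carbon homologation mild enough for an electron-rich aryl aldehyde.

## Other disconnections considered

Alternative 1: The cuts are C2–C1' and C3–O.
- Forward step: chromone A1 would take up the ring B arylzinc chloride A2 at C2 under [RhCl(C2H4)2]2 and one antipode of BINAP. ClSiMe3 would trap the enolate as the same silyl enol ether as 14, and dimethyldioxirane added to the same flask would oxidise C3 to give A3, which is identical with 16.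
- In favour: C2 is set by the catalyst and C3 by the substrate in one flask, the enolate is silylated as it forms and is never free, and ring B enters late, so the route is convergent and easy to vary.
- Against: A1 has to be built first, about three steps from 4 (C-acetylation, condensation with a formamide acetal, ring closure). The peri 5-methoxy group and three donor oxygens make C2 of A1 a hindered, weak acceptor. A2 must be prepared and used in excess. The oxidant would have to work in a flask still holding phosphine, zinc salts and surplus A2, all of which consume it.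
- Comparison: it is the better plan in stereochemical step economy (one flask against steps 7 and 8) and in avoiding high-pressure hydrogen, and it is equal in the logic for C3, since both plans pass through the same enol ether. It is weaker in skeletal economy, because ring C and the C2–aryl bond are made in separate operations. The total step count should be about the same.

Alternative 2: The cut is the aryl ether bond C8a–O1.
- Forward step: Ag2O would oxidise the acyclic catechol A4 to the ortho-quinone A5. The secondary hydroxyl would add to C8a, the beta carbon of the quinone enone (6-endo-trig), and tautomerisation would restore the catechol in A6, one hydrogenolysis away from the target.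
- In favour: the C3 methoxy group and the free 5,6-diol are present from the start, so neither a late O-methylation nor a peri-demethylation is needed, and both stereocentres would come from one stereoselective aldol addition to 7.
- Against: O1 has to be created by oxidising a C–H position with an alcohol nucleophile, a closure with little analogy for flavanones. A6 is more electron-rich than A4 and should be oxidised further by the same reagent. The beta-hydroxy ketone of A4 can dehydrate or cleave by retro-aldol reaction on the basic silver oxide. The aldol step must control relative and absolute configuration next to a catechol that itself needs selective handling.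
- Comparison: it is the better plan in functional-group and protecting-group economy at the end, and equal in closing ring C late from two aromatic pieces. It is weaker in mechanism, since O1 is present from the outset in 5, and in the reliability of stereocontrol. The step count could be similar or slightly lower on paper, but it rests on the least secure ring closure of the four plans.

Alternative 3: The cut is the C3=C4 bond of a flav-3-ene, that is the C3–C4 bond of ring C.
- Forward step: diene A7 would close with the second-generation Grubbs catalyst RuCl2(H2IMes)(PCy3)(=CHPh) to chromene A8 with loss of ethylene. Dihydroxylation anti to the aryl group, oxidation of the benzylic carbinol (arriving at 16), methylation and deprotection would follow.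
- In favour: the conditions are neutral and tolerant. C2 is fixed before the ring exists, for example by asymmetric allylic etherification of the phenol with [Ir(cod)Cl]2 and a chiral phosphoramidite. Closing a styrene onto an allyl aryl ether is a favourable six-membered metathesis.
- Against: A8 is two oxidation levels short at C4 and lacks the C3 oxygen, so about three further redox operations are needed where the carbonylative plan delivers C4 as a carbonyl at once. A7 needs two more steps from 5 (vinylation of the carbon–iodine bond, then O-allylation). The C2–H bond of A7 and A8 is allylic, benzylic and alpha to oxygen, which invites double-bond migration by ruthenium hydrides and ionisation. The donor-rich ring C of A8 is prone to oxidative aromatisation.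
- Comparison: it is the better plan in operational safety (no CO, no high-pressure hydrogen) and arguably in the generality of C2 control, and the ring-closing event is equally reliable. It is weaker in redox and step economy, by about three to four steps between 5 and 16.

Key step: step 6

Assumption: the (R,R) antipode of the carbene precursor SINpEt·HBF4 (1,3-bis[1-(naphthalen-1-yl)ethyl]-4,5-dihydroimidazolium tetrafluoroborate) is taken to deliver hydrogen to the face of C2 that gives the 2S flavanone; if the sense of induction is the opposite, the (S,S) antipode is used and nothing else changes.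

## Route

Step 1
Reactants: 1 syringaldehyde (4-hydroxy-3,5-dimethoxybenzaldehyde)
Product: 2 4-(benzyloxy)-3,5-dimethoxybenzaldehyde
Conditions: BnBr, K2CO3, DMF, 60 °C
Reagents that add atoms: benzyl bromide, BrCc1ccccc1
Why: Williamson ether synthesis on the only hydroxyl; the benzyl group marks the future O6 as different from its two methylated neighbours and should survive every step up to the final BCl3 treatment.

Step 2
Reactants: 2 4-(benzyloxy)-3,5-dimethoxybenzaldehyde
Product: 4 4-(benzyloxy)-3,5-dimethoxyphenol, via aryl formate 3 (not isolated)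
Conditions: mCPBA, CH2Cl2, 0 °C → rt; then K2CO3 (cat.), MeOH, rt
Reagents that add atoms: 3-chloroperoxybenzoic acid (mCPBA), O=C(OO)c1cccc(Cl)c1
Why: Baeyer–Villiger oxidation of an electron-rich benzaldehyde (the aryl group migrates in preference to hydrogen) gives formate 3, which is methanolysed to the phenol; a peracid is used because 2 has no free ortho or para hydroxyl and so cannot undergo a true Dakin oxidation with alkaline hydrogen peroxide.

Step 3
Reactants: 4 4-(benzyloxy)-3,5-dimethoxyphenol
Product: 5 4-(benzyloxy)-2-iodo-3,5-dimethoxyphenol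
Conditions: NIS (1.0 equiv), TsOH·H2O (10 mol%), MeCN, 0 °C
Reagents that add atoms: N-iodosuccinimide, O=C1CCC(=O)N1I
Why: Electrophilic aromatic iodination ortho to the hydroxyl; the two open positions of 4 are equivalent by symmetry, so only one mono-iodide can form, and one equivalent of reagent at low temperature limits di-iodination.

Step 4
Reactants: 6 3-hydroxy-4,5-dimethoxybenzaldehyde
Product: 7 3-(benzyloxy)-4,5-dimethoxybenzaldehyde
Conditions: BnBr, K2CO3, DMF, 60 °C
Reagents that add atoms: benzyl bromide, BrCc1ccccc1
Why: Williamson ether synthesis; the benzyl group masks the phenol that must end free at C3' and keeps it out of the palladium chemistry and the later O-methylation.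

Step 5
Reactants: 7 3-(benzyloxy)-4,5-dimethoxybenzaldehyde
Product: 8 1-(benzyloxy)-5-ethynyl-2,3-dimethoxybenzene
Conditions: dimethyl (1-diazo-2-oxopropyl)phosphonate, K2CO3, MeOH, 0 °C → rt
Reagents that add atoms: dimethyl (1-diazo-2-oxopropyl)phosphonate, CC(=O)C(=[N+]=[N-])P(=O)(OC)OC
Why: Seyferth–Gilbert homologation in the Ohira–Bestmann version: methoxide deacylates the reagent, the diazomethylphosphonate anion olefinates the aldehyde, and loss of N2 with a 1,2-hydrogen shift gives the terminal alkyne; the carbonate conditions leave the benzyl ether untouched.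

Step 6
Reactants: 5 4-(benzyloxy)-2-iodo-3,5-dimethoxyphenol; 8 1-(benzyloxy)-5-ethynyl-2,3-dimethoxybenzene; 9 carbon monoxide
Product: 11 6-(benzyloxy)-2-[3-(benzyloxy)-4,5-dimethoxyphenyl]-5,7-dimethoxy-4H-chromen-4-one, via ynone 10 (not isolated)
Conditions: PdCl2(PPh3)2 (5 mol%), CO (20 bar), Et2NH, 120 °C, autoclave
Reagents that add atoms: none
Why: Carbonylative Sonogashira coupling with cyclisation in the same flask. The divalent palladium precatalyst is reduced by the amine to zerovalent palladium, which inserts into the carbon–iodine bond of 5; migratory insertion of 9 gives an aroylpalladium iodide, and the amine-activated terminal alkyne 8 is transferred to palladium and reductively eliminated with the acyl group to give ynone 10 (C4a–C4 and C4–C3). The phenoxide of 10 then adds to the alkyne carbon that bears ring B in a 6-endo-dig oxa-Michael closure (O1–C2) and protonation at C3 gives 11; ring C is the only ring closed. The closest known reaction type is the palladium-catalysed carbonylative annulation of 2-iodophenols with aryl acetylenes to flavones in secondary amines. No stereocentre is formed, so no stereocontrol is needed. Carbonylative coupling is favoured over direct alkynylation by the CO pressure, the absence of copper and the electron-rich, doubly ortho-substituted aryl–palladium bond, which inserts CO readily. The 6-endo closure is favoured over the 5-exo closure by the conjugate polarisation of the ynone, which makes the ring B-bearing carbon the electrophilic site, and by diethylamine, which acts as base and as a reversible nucleophilic activator of that carbon. The ring A pattern is secured by symmetry, because 5 is the only mono-iodide that 4 can give.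

Step 7
Reactants: 11 6-(benzyloxy)-2-[3-(benzyloxy)-4,5-dimethoxyphenyl]-5,7-dimethoxy-4H-chromen-4-one
Product: 13 (2S)-6-(benzyloxy)-2-[3-(benzyloxy)-4,5-dimethoxyphenyl]-5,7-dimethoxy-2,3-dihydro-4H-chromen-4-one, via flavan-4-ol 12 (not isolated)
Conditions: Ru(cod)(2-methylallyl)2 (5 mol%), (R,R)-SINpEt·HBF4 (10 mol%), KOt-Bu (15 mol%), hexane, 70 °C; then 11, H2 (120 bar), toluene, rt; then Dess–Martin periodinane, CH2Cl2, rt
Reagents that add atoms: none
Why: Asymmetric hydrogenation of a flavone with a ruthenium complex of a chiral N-heterocyclic carbene, in which the ligand decides which face of C2 receives hydrogen (2S) and homogeneous ruthenium should leave the benzyl ethers intact. Because this catalyst also reduces the ketone, the C4-epimeric carbinols 12 are returned to the ketone by Dess–Martin oxidation, which is neither basic nor strongly acidic and so should not endanger C2.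

Step 8
Reactants: 13 (2S)-6-(benzyloxy)-2-[3-(benzyloxy)-4,5-dimethoxyphenyl]-5,7-dimethoxy-2,3-dihydro-4H-chromen-4-one
Product: 16 (2R,3R)-6-(benzyloxy)-2-[3-(benzyloxy)-4,5-dimethoxyphenyl]-3-hydroxy-5,7-dimethoxy-2,3-dihydro-4H-chromen-4-one, via silyl enol ether 14 (not isolated), via silyloxy epoxide 15 (not isolated)
Conditions: LiN(i-Pr)2, Me3SiCl (in situ), THF, −78 °C; pentane, filter; then dimethyldioxirane, acetone/CH2Cl2, −40 → 0 °C; then 0.5 M HCl, MeOH, 0 °C
Reagents that add atoms: dimethyldioxirane, CC1(C)OO1
Why: Rubottom oxidation: kinetic enolisation with silylation in the same flask gives 14 before the lithium enolate can expel O1, dimethyldioxirane epoxidises the enol ether on the face anti to the C2 aryl group to give 15, and acid opens 15 to the alpha-hydroxy ketone. The new C3 centre is therefore trans to the aryl group (3R), which is also the more stable diequatorial arrangement; C2 is spatially unchanged and its descriptor turns from S to R only because the new oxygen raises the priority of C3.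

Step 9
Reactants: 16 (2R,3R)-6-(benzyloxy)-2-[3-(benzyloxy)-4,5-dimethoxyphenyl]-3-hydroxy-5,7-dimethoxy-2,3-dihydro-4H-chromen-4-one
Product: 17 (2R,3R)-6-(benzyloxy)-2-[3-(benzyloxy)-4,5-dimethoxyphenyl]-3,5,7-trimethoxy-2,3-dihydro-4H-chromen-4-one
Conditions: MeI, Ag2O, 4 Å MS, CH2Cl2, rt, dark
Reagents that add atoms: iodomethane, CI
Why: Purdie methylation: Ag2O activates the iodide and takes up HI without forming a free alkoxide, so neither ring opening by beta-elimination nor epimerisation at C3 should be triggered. No phenol is free at this stage, so the C3 hydroxyl is the only site that can be methylated, and O-alkylation leaves both stereocentres untouched.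

Step 10
Reactants: 17 (2R,3R)-6-(benzyloxy)-2-[3-(benzyloxy)-4,5-dimethoxyphenyl]-3,5,7-trimethoxy-2,3-dihydro-4H-chromen-4-one
Product: 18 (2R,3R)-5,6-dihydroxy-2-(3-hydroxy-4,5-dimethoxyphenyl)-3,7-dimethoxy-2,3-dihydro-4H-chromen-4-one
Conditions: BCl3 (6 equiv), C6HMe5 (4 equiv), CH2Cl2, −78 → 0 °C; then H2O, 0 °C
Reagents that add atoms: none
Why: Lewis-acid ether cleavage in one operation: BCl3 removes the two aryl benzyl ethers at low temperature, with pentamethylbenzene capturing the benzyl cation by Friedel–Crafts alkylation, and on warming the boron held between the C4 carbonyl and O5 activates only the peri methyl ether for attack by chloride. The four other methyl ethers lack this six-membered chelate, and no base or oxidant touches the stereocentres or the newly freed catechol.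

## Compound list

1 | syringaldehyde (4-hydroxy-3,5-dimethoxybenzaldehyde) | COc1cc(C=O)cc(OC)c1O | starting material
2 | 4-(benzyloxy)-3,5-dimethoxybenzaldehyde | COc1cc(C=O)cc(OC)c1OCc1ccccc1 | intermediate
3 | 4-(benzyloxy)-3,5-dimethoxyphenyl formate | COc1cc(OC=O)cc(OC)c1OCc1ccccc1 | intermediate (not isolated)
4 | 4-(benzyloxy)-3,5-dimethoxyphenol | COc1cc(O)cc(OC)c1OCc1ccccc1 | intermediate
5 | 4-(benzyloxy)-2-iodo-3,5-dimethoxyphenol | COc1cc(O)c(I)c(OC)c1OCc1ccccc1 | intermediate
6 | 3-hydroxy-4,5-dimethoxybenzaldehyde | COc1cc(C=O)cc(O)c1OC | starting material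
7 | 3-(benzyloxy)-4,5-dimethoxybenzaldehyde | COc1cc(C=O)cc(OCc2ccccc2)c1OC | intermediate
8 | 1-(benzyloxy)-5-ethynyl-2,3-dimethoxybenzene | C#Cc1cc(OCc2ccccc2)c(OC)c(OC)c1 | intermediate
9 | carbon monoxide | [C-]#[O+] | starting material
10 | 1-[3-(benzyloxy)-6-hydroxy-2,4-dimethoxyphenyl]-3-[3-(benzyloxy)-4,5-dimethoxyphenyl]prop-2-yn-1-one | COc1cc(O)c(C(=O)C#Cc2cc(OCc3ccccc3)c(OC)c(OC)c2)c(OC)c1OCc1ccccc1 | intermediate (not isolated)
11 | 6-(benzyloxy)-2-[3-(benzyloxy)-4,5-dimethoxyphenyl]-5,7-dimethoxy-4H-chromen-4-one | COc1cc2oc(-c3cc(OCc4ccccc4)c(OC)c(OC)c3)cc(=O)c2c(OC)c1OCc1ccccc1 | intermediate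
12 | (2S,4RS)-6-(benzyloxy)-2-[3-(benzyloxy)-4,5-dimethoxyphenyl]-5,7-dimethoxy-3,4-dihydro-2H-chromen-4-ol (both C4 epimers; C4 is lost on oxidation) | COc1cc2c(c(OC)c1OCc1ccccc1)C(O)C[C@@H](c1cc(OCc3ccccc3)c(OC)c(OC)c1)O2 | intermediate (not isolated)
13 | (2S)-6-(benzyloxy)-2-[3-(benzyloxy)-4,5-dimethoxyphenyl]-5,7-dimethoxy-2,3-dihydro-4H-chromen-4-one | COc1cc2c(c(OC)c1OCc1ccccc1)C(=O)C[C@@H](c1cc(OCc3ccccc3)c(OC)c(OC)c1)O2 | intermediate
14 | {[(2S)-6-(benzyloxy)-2-[3-(benzyloxy)-4,5-dimethoxyphenyl]-5,7-dimethoxy-2H-chromen-4-yl]oxy}trimethylsilane | COc1cc2c(c(OC)c1OCc1ccccc1)C(O[Si](C)(C)C)=C[C@@H](c1cc(OCc3ccccc3)c(OC)c(OC)c1)O2 | intermediate (not isolated)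
15 | (2R,3R,4R)-6-(benzyloxy)-2-[3-(benzyloxy)-4,5-dimethoxyphenyl]-3,4-epoxy-5,7-dimethoxy-4-[(trimethylsilyl)oxy]-3,4-dihydro-2H-chromene (oxirane oxygen anti to the C2 aryl group) | COc1cc2c(c(OC)c1OCc1ccccc1)[C@]3(O[Si](C)(C)C)O[C@@H]3[C@@H](c1cc(OCc4ccccc4)c(OC)c(OC)c1)O2 | intermediate (not isolated)
16 | (2R,3R)-6-(benzyloxy)-2-[3-(benzyloxy)-4,5-dimethoxyphenyl]-3-hydroxy-5,7-dimethoxy-2,3-dihydro-4H-chromen-4-one | COc1cc2c(c(OC)c1OCc1ccccc1)C(=O)[C@H](O)[C@@H](c1cc(OCc3ccccc3)c(OC)c(OC)c1)O2 | intermediate
17 | (2R,3R)-6-(benzyloxy)-2-[3-(benzyloxy)-4,5-dimethoxyphenyl]-3,5,7-trimethoxy-2,3-dihydro-4H-chromen-4-one | COc1cc2c(c(OC)c1OCc1ccccc1)C(=O)[C@H](OC)[C@@H](c1cc(OCc3ccccc3)c(OC)c(OC)c1)O2 | intermediate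
18 | (2R,3R)-5,6-dihydroxy-2-(3-hydroxy-4,5-dimethoxyphenyl)-3,7-dimethoxy-2,3-dihydro-4H-chromen-4-one | COc1cc2c(c(O)c1O)C(=O)[C@H](OC)[C@@H](c1cc(O)c(OC)c(OC)c1)O2 | target

## Step count and least certain steps

Total: 10 steps. Longest linear sequence: 8 steps (1, 2, 3, 6, 7, 8, 9, 10); the ring B branch (steps 4 and 5) joins at step 6.

**Step 6 (key step).** Oxidative addition into the electron-rich carbon–iodine bond, flanked by a hydroxyl and a methoxy group, is likely to be slow. Hydrodeiodination, capture of the aroylpalladium species by diethylamine (aminocarbonylation) or alkynylation without CO uptake may then compete. A further risk is partial 5-exo closure of the ynone.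
- Fallback: sets out from 5 and 7 and returns at 11, building the flavone without palladium carbonylation.
- Stille coupling of 5 with tributyl(1-ethoxyvinyl)stannane (PdCl2(PPh3)2, toluene, 100 °C) gives 4-(benzyloxy)-2-(1-ethoxyethenyl)-3,5-dimethoxyphenol F1.
- Acidic work-up (1 M HCl) hydrolyses F1 to 1-[3-(benzyloxy)-6-hydroxy-2,4-dimethoxyphenyl]ethan-1-one F2.
- Claisen–Schmidt condensation of F2 with 7 (KOH, EtOH, rt) gives (2E)-1-[3-(benzyloxy)-6-hydroxy-2,4-dimethoxyphenyl]-3-[3-(benzyloxy)-4,5-dimethoxyphenyl]prop-2-en-1-one F3.
- Oxidative cyclisation of F3 (cat. I2, DMSO, 130 °C) gives 11.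

**Step 7.** Face discrimination may be insufficient, because the peri 5-methoxy group and the bulky, donor-rich ring B differ from simple flavones. Partial hydrogenation of an aromatic ring under forcing pressure is a second risk.
- Fallback: sets out from 5 and 7 and returns at 13, replacing catalytic face selection by resolution at the cost of at most half of the material.
- The chalcone F3 is made as in the fallback for step 6, through F1 and F2.
- Cyclisation of F3 (NaOAc, EtOH, reflux) gives racemic 6-(benzyloxy)-2-[3-(benzyloxy)-4,5-dimethoxyphenyl]-5,7-dimethoxy-2,3-dihydro-4H-chromen-4-one F4.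
- Kinetic resolution by asymmetric transfer hydrogenation is then applied, using the antipode of RhCl(C5Me5)(TsDPEN) that reduces the 2R ketone faster (HCO2H/Et3N, EtOAc, rt). It should leave 13 and convert the unwanted enantiomer into (2R,4R)-6-(benzyloxy)-2-[3-(benzyloxy)-4,5-dimethoxyphenyl]-5,7-dimethoxy-3,4-dihydro-2H-chromen-4-ol F5, which is separated.

**Step 8.** The most likely failure is erosion of the C2 configuration by beta-elimination of O1 from the lithium enolate before silylation, made worse if deprotonation next to the hindered, peri-substituted carbonyl is slow.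
- Fallback: sets out from 12 (isolated by leaving out the oxidation of step 7) and returns at 16. The C3 oxygen comes from alkene dihydroxylation, so no enolate is formed.
- Dehydration of 12 (Burgess reagent, toluene, 50 °C) gives (2S)-6-(benzyloxy)-2-[3-(benzyloxy)-4,5-dimethoxyphenyl]-5,7-dimethoxy-2H-chromene F6 (the same compound as A8).
- Upjohn dihydroxylation anti to the aryl group (cat. OsO4, NMO, acetone/H2O) gives (2R,3S,4S)-6-(benzyloxy)-2-[3-(benzyloxy)-4,5-dimethoxyphenyl]-5,7-dimethoxy-3,4-dihydro-2H-chromene-3,4-diol F7.
- Selective oxidation of the benzylic C4 carbinol (activated MnO2, CH2Cl2) gives 16.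

**Step 9.** The alpha-ketol may be dehydrogenated towards the aromatic pyranone on the silver oxide surface. Alkylation of the hindered secondary hydroxyl may also be slow enough for epimerisation or ring opening to creep in.
- Fallback: sets out from 16 and returns at 17. The mode of activation is changed: the methyl donor is made electrophilic under acid catalysis (Me3SiCHN2, cat. HBF4, CH2Cl2, 0 °C), so no base or metal oxide is present.
- This fallback makes no new compound (F0).

**Step 10.** The main risk is over-demethylation: the central 4'-methoxy group of the 1,2,3-trioxygenated ring B, and the 7-methoxy group next to a boron-bound O6, are the most exposed. Lewis-acid ionisation of the benzylic C2–O1 bond with loss of configuration is the second risk.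
- Fallback: sets out from 11 and returns at 18. The peri methyl is exchanged for benzyl at the achiral flavone stage, so the last step is a neutral hydrogenolysis.
- BCl3 and pentamethylbenzene (CH2Cl2, −78 → 0 °C) convert 11 into 5,6-dihydroxy-2-(3-hydroxy-4,5-dimethoxyphenyl)-7-methoxy-4H-chromen-4-one F8.
- BnBr, K2CO3 (DMF, 70 °C) gives 5,6-bis(benzyloxy)-2-[3-(benzyloxy)-4,5-dimethoxyphenyl]-7-methoxy-4H-chromen-4-one F9.
- The operations of step 7 give (2S)-5,6-bis(benzyloxy)-2-[3-(benzyloxy)-4,5-dimethoxyphenyl]-7-methoxy-2,3-dihydro-4H-chromen-4-one F10.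
- Those of step 8 give (2R,3R)-5,6-bis(benzyloxy)-2-[3-(benzyloxy)-4,5-dimethoxyphenyl]-3-hydroxy-7-methoxy-2,3-dihydro-4H-chromen-4-one F11.
- Those of step 9 give (2R,3R)-5,6-bis(benzyloxy)-2-[3-(benzyloxy)-4,5-dimethoxyphenyl]-3,7-dimethoxy-2,3-dihydro-4H-chromen-4-one F12.
- H2 over Pd/C (EtOAc, rt) then releases 18.

## Further compounds

F1 | step 6 | 4-(benzyloxy)-2-(1-ethoxyethenyl)-3,5-dimethoxyphenol | C=C(OCC)c1c(O)cc(OC)c(OCc2ccccc2)c1OC
F2 | step 6 | 1-[3-(benzyloxy)-6-hydroxy-2,4-dimethoxyphenyl]ethan-1-one | CC(=O)c1c(O)cc(OC)c(OCc2ccccc2)c1OC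
F3 | step 6 | (2E)-1-[3-(benzyloxy)-6-hydroxy-2,4-dimethoxyphenyl]-3-[3-(benzyloxy)-4,5-dimethoxyphenyl]prop-2-en-1-one | COc1cc(O)c(C(=O)/C=C/c2cc(OCc3ccccc3)c(OC)c(OC)c2)c(OC)c1OCc1ccccc1
F4 | step 7 | racemic 6-(benzyloxy)-2-[3-(benzyloxy)-4,5-dimethoxyphenyl]-5,7-dimethoxy-2,3-dihydro-4H-chromen-4-one | COc1cc2c(c(OC)c1OCc1ccccc1)C(=O)CC(c1cc(OCc3ccccc3)c(OC)c(OC)c1)O2
F5 | step 7 | (2R,4R)-6-(benzyloxy)-2-[3-(benzyloxy)-4,5-dimethoxyphenyl]-5,7-dimethoxy-3,4-dihydro-2H-chromen-4-ol | COc1cc2c(c(OC)c1OCc1ccccc1)[C@H](O)C[C@H](c1cc(OCc3ccccc3)c(OC)c(OC)c1)O2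
F6 | step 8 | (2S)-6-(benzyloxy)-2-[3-(benzyloxy)-4,5-dimethoxyphenyl]-5,7-dimethoxy-2H-chromene | COc1cc2c(c(OC)c1OCc1ccccc1)C=C[C@@H](c1cc(OCc3ccccc3)c(OC)c(OC)c1)O2
F7 | step 8 | (2R,3S,4S)-6-(benzyloxy)-2-[3-(benzyloxy)-4,5-dimethoxyphenyl]-5,7-dimethoxy-3,4-dihydro-2H-chromene-3,4-diol | COc1cc2c(c(OC)c1OCc1ccccc1)[C@H](O)[C@H](O)[C@@H](c1cc(OCc3ccccc3)c(OC)c(OC)c1)O2
F0 | step 9 | none | none
F8 | step 10 | 5,6-dihydroxy-2-(3-hydroxy-4,5-dimethoxyphenyl)-7-methoxy-4H-chromen-4-one | COc1cc2oc(-c3cc(O)c(OC)c(OC)c3)cc(=O)c2c(O)c1O
F9 | step 10 | 5,6-bis(benzyloxy)-2-[3-(benzyloxy)-4,5-dimethoxyphenyl]-7-methoxy-4H-chromen-4-one | COc1cc2oc(-c3cc(OCc4ccccc4)c(OC)c(OC)c3)cc(=O)c2c(OCc2ccccc2)c1OCc1ccccc1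
F10 | step 10 | (2S)-5,6-bis(benzyloxy)-2-[3-(benzyloxy)-4,5-dimethoxyphenyl]-7-methoxy-2,3-dihydro-4H-chromen-4-one | COc1cc2c(c(OCc3ccccc3)c1OCc1ccccc1)C(=O)C[C@@H](c1cc(OCc3ccccc3)c(OC)c(OC)c1)O2
F11 | step 10 | (2R,3R)-5,6-bis(benzyloxy)-2-[3-(benzyloxy)-4,5-dimethoxyphenyl]-3-hydroxy-7-methoxy-2,3-dihydro-4H-chromen-4-one | COc1cc2c(c(OCc3ccccc3)c1OCc1ccccc1)C(=O)[C@H](O)[C@@H](c1cc(OCc3ccccc3)c(OC)c(OC)c1)O2
F12 | step 10 | (2R,3R)-5,6-bis(benzyloxy)-2-[3-(benzyloxy)-4,5-dimethoxyphenyl]-3,7-dimethoxy-2,3-dihydro-4H-chromen-4-one | COc1cc2c(c(OCc3ccccc3)c1OCc1ccccc1)C(=O)[C@H](OC)[C@@H](c1cc(OCc3ccccc3)c(OC)c(OC)c1)O2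
A1 | alternative 1 | 6-(benzyloxy)-5,7-dimethoxy-4H-chromen-4-one | COc1cc2occc(=O)c2c(OC)c1OCc1ccccc1
A2 | alternative 1 | [3-(benzyloxy)-4,5-dimethoxyphenyl]zinc chloride | COc1cc([Zn]Cl)cc(OCc2ccccc2)c1OC
A3 | alternative 1 | (2R,3R)-6-(benzyloxy)-2-[3-(benzyloxy)-4,5-dimethoxyphenyl]-3-hydroxy-5,7-dimethoxy-2,3-dihydro-4H-chromen-4-one (identical with 16) | COc1cc2c(c(OC)c1OCc1ccccc1)C(=O)[C@H](O)[C@@H](c1cc(OCc3ccccc3)c(OC)c(OC)c1)O2
A4 | alternative 2 | (2R,3R)-3-[3-(benzyloxy)-4,5-dimethoxyphenyl]-1-(2,3-dihydroxy-4-methoxyphenyl)-3-hydroxy-2-methoxypropan-1-one | COc1ccc(C(=O)[C@H](OC)[C@H](O)c2cc(OCc3ccccc3)c(OC)c(OC)c2)c(O)c1O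
A5 | alternative 2 | 3-{(2R,3R)-3-[3-(benzyloxy)-4,5-dimethoxyphenyl]-3-hydroxy-2-methoxypropanoyl}-6-methoxycyclohexa-3,5-diene-1,2-dione | COC1=CC=C(C(=O)[C@H](OC)[C@H](O)c2cc(OCc3ccccc3)c(OC)c(OC)c2)C(=O)C1=O
A6 | alternative 2 | (2R,3R)-2-[3-(benzyloxy)-4,5-dimethoxyphenyl]-5,6-dihydroxy-3,7-dimethoxy-2,3-dihydro-4H-chromen-4-one | COc1cc2c(c(O)c1O)C(=O)[C@H](OC)[C@@H](c1cc(OCc3ccccc3)c(OC)c(OC)c1)O2
A7 | alternative 3 | 2-(benzyloxy)-5-({(1S)-1-[3-(benzyloxy)-4,5-dimethoxyphenyl]prop-2-en-1-yl}oxy)-4-ethenyl-1,3-dimethoxybenzene | COc1cc(O[C@@H](C=C)c2cc(OCc3ccccc3)c(OC)c(OC)c2)c(C=C)c(OC)c1OCc1ccccc1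
A8 | alternative 3 | (2S)-6-(benzyloxy)-2-[3-(benzyloxy)-4,5-dimethoxyphenyl]-5,7-dimethoxy-2H-chromene | COc1cc2c(c(OC)c1OCc1ccccc1)C=C[C@@H](c1cc(OCc3ccccc3)c(OC)c(OC)c1)O2
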